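**Retrosynthetic overview**

1. The target is the ring-opened, O-methylated and 8-O-acetylated form of the 12,8β-lactone 24. The 3β-angelate comes from a 3-ketone, the 8β-oxygen from iodolactonisation of a C8=C9 alkene, and that alkene from a C9 ketone.
2. Ring A (5α-OH, C3–O, C4=C15, C2H2) is read as an opened 7-oxabicyclo[2.2.1]heptene: the C5 oxygen once bridged C5 and C2 and C3=C4(C15) was its alkene. A singlet-oxygen ene reaction and SmI2 cleavage of C2–O unmask it.
3. Key disconnection, C1–C2 and C5–C10 together: intramolecular Diels–Alder reaction of a 2-alkyl-3-methylfuran (C2, C3, C4, C5 and the C5 oxygen) with an isopropenyl ketone (C1=C10(C14)–C9=O). The enabling feature is that in ring A the oxygen-bearing C5 and C2 stand 1,4 with C15 on C4, which is the footprint of a furan, while ring B is only the four-carbon tether C6–C9 from furan carbon C5 to dienophile carbon C10.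
4. The acyclic precursor 12 comes from 3-methylfuran-2-carbaldehyde (furan and C6), a 2-(alkoxycarbonyl)allyl bromide (C7–C9, C11–C13) and isopropenylmagnesium bromide (C1, C10, C14). C7 is set by asymmetric allylation, and the carbinol oxygen on C6 is then removed.
5. Order of ring formation: rings A and B together in step 7, then a temporary γ-lactone ring in step 11 that is opened again in step 16.

Key step: step 7

Convention: eudesmane numbering is used (C1–C10 ring carbons, C11–C13 the acrylate unit, C14 the methyl on C10, C15 the carbon on C4); β is the face of C14, α the opposite face.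
Assumption: the carbinol carbon of 8 is drawn syn to C7; this has no consequence because that centre is removed in step 5, and the ligand antipode is the one that gives (S) at C7.

**Step 1**
Reactants: 1 N-methoxy-N-methylacetamide; 2 tert-butyl 2-(bromomethyl)prop-2-enoate
Product: 4 tert-butyl 5-[methoxy(methyl)amino]-2-methylidene-5-oxopentanoate, via lithium enolate 3 (not isolated)
Conditions: LiN(iPr)2, THF, −78 °C; then 2, −78 → −40 °C
Reagents that add atoms: none
Why: Enolate alkylation by SN2′ addition–elimination on the 2-(bromomethyl)acrylate should give the 2-methyleneglutarate skeleton C13=C11(C12)–C7–C8–C9 without creating a stereocentre.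

**Step 2**
Reactants: 4 tert-butyl 5-[methoxy(methyl)amino]-2-methylidene-5-oxopentanoate
Product: 5 tert-butyl (2Z)-2-(bromomethyl)-5-[methoxy(methyl)amino]-5-oxopent-2-enoate
Conditions: N-bromosuccinimide, AIBN (cat), PhCF3, 80 °C
Reagents that add atoms: N-bromosuccinimide, O=C1CCC(=O)N1Br
Why: Wohl–Ziegler bromination should abstract the only allylic hydrogen (on C7) and trap the 2-(alkoxycarbonyl)allyl radical at its unsubstituted terminus, giving the conjugated primary allylic bromide, whose E and Z forms converge in step 3.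

**Step 3**
Reactants: 5 tert-butyl (2Z)-2-(bromomethyl)-5-[methoxy(methyl)amino]-5-oxopent-2-enoate; 6 3-methylfuran-2-carbaldehyde
Product: 8 tert-butyl (3S,4R)-4-hydroxy-3-{2-[methoxy(methyl)amino]-2-oxoethyl}-2-methylidene-4-(3-methylfuran-2-yl)butanoate, via trimethylsilyl ether 7 (not isolated)
Conditions: CrCl2 (10 mol %), chiral 1,8-bis(oxazolin-2-yl)carbazole ligand (12 mol %, antipode giving the 4R carbinol), Mn powder, Me3SiCl, Et3N (20 mol %), THF, rt; then 1 M aq citric acid, 0 °C
Reagents that add atoms: none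
Why: Catalytic asymmetric Nozaki–Hiyama–Kishi 2-(alkoxycarbonyl)allylation: the allylchromium species from 5 should add through its substituted γ-carbon (C7) in a closed chair transition state, in which the chiral ligand selects the aldehyde face and the chair ties the configuration of C7 (S) to that of the carbinol carbon (syn), and mild acid then removes the silyl group.

**Step 4**
Reactants: 8 tert-butyl (3S,4R)-4-hydroxy-3-{2-[methoxy(methyl)amino]-2-oxoethyl}-2-methylidene-4-(3-methylfuran-2-yl)butanoate
Product: 9 tert-butyl (3S,4R)-4-[(1H-imidazol-1-ylcarbonothioyl)oxy]-3-{2-[methoxy(methyl)amino]-2-oxoethyl}-2-methylidene-4-(3-methylfuran-2-yl)butanoate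
Conditions: 1,1′-thiocarbonyldiimidazole, DMAP (cat), CH2Cl2, rt
Reagents that add atoms: 1,1′-thiocarbonyldiimidazole, S=C(n1ccnc1)n1ccnc1
Why: O-Thioacylation of the secondary furylic alcohol gives the thiocarbonyl derivative needed for radical deoxygenation and touches no stereocentre.

**Step 5**
Reactants: 9 tert-butyl (3S,4R)-4-[(1H-imidazol-1-ylcarbonothioyl)oxy]-3-{2-[methoxy(methyl)amino]-2-oxoethyl}-2-methylidene-4-(3-methylfuran-2-yl)butanoate
Product: 10 tert-butyl (3S)-5-[methoxy(methyl)amino]-2-methylidene-3-[(3-methylfuran-2-yl)methyl]-5-oxopentanoate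
Conditions: Bu3SnH (slow addition), AIBN (cat), toluene, 90 °C
Reagents that add atoms: none
Why: Barton–McCombie deoxygenation: the tin radical adds to the thiocarbonyl group, the C6–O bond fragments to the stabilised furylmethyl radical and hydrogen transfer gives the CH2 group, a radical path that cannot epimerise or eliminate at the neighbouring C7 stereocentre.

**Step 6**
Reactants: 10 tert-butyl (3S)-5-[methoxy(methyl)amino]-2-methylidene-3-[(3-methylfuran-2-yl)methyl]-5-oxopentanoate
Product: 12 tert-butyl 2-[(2S)-5-methyl-1-(3-methylfuran-2-yl)-4-oxohex-5-en-2-yl]prop-2-enoate, via bromomagnesium hemiaminal 11 (not isolated)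
Conditions: isopropenylmagnesium bromide, THF, −20 → 0 °C; aq NH4Cl
Reagents that add atoms: isopropenylmagnesium bromide, C=C(C)[Mg]Br
Why: Weinreb ketone synthesis: the chelated tetrahedral adduct should stop at mono-addition and release the isopropenyl ketone on work-up, while the hindered tert-butyl ester is left alone and C7 is not touched.

**Step 7**
Reactants: 12 tert-butyl 2-[(2S)-5-methyl-1-(3-methylfuran-2-yl)-4-oxohex-5-en-2-yl]prop-2-enoate
Product: 13 tert-butyl 2α,5α-epoxy-9-oxoeudesma-3,11(13)-dien-12-oate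
Conditions: MeAlCl2 (2.2 equiv), CH2Cl2 (0.01 M), −78 °C; quench at −78 °C with Et3N–MeOH
Reagents that add atoms: none
Why: Coordination of MeAlCl2 to the C9 ketone lowers the LUMO of the C1=C10 isopropenyl ketone, and the furan diene (C2=C3–C4=C5) adds to it in a normal-demand intramolecular Diels–Alder reaction that forms C1–C2 and C5–C10 in one concerted, asynchronous event. The closest known reaction type is the Lewis-acid-promoted intramolecular Diels–Alder reaction of furans that carry an enone at the end of a four-atom all-carbon tether, which at low temperature gives oxatricyclic ketones, also with a methyl group on the inner dienophile carbon. Ring A closes by the [4+2] cycloaddition itself, as a 7-oxabicyclo[2.2.1]heptene whose bridge C2–O–C5 is the later 5α-hydroxyl, and ring B closes as the six-membered ring spanned by the tether C6–C9 (type 1 mode, tether on a diene terminus and on the inner dienophile carbon). The tether has to lie exo, syn to the oxygen bridge, which places the C5 oxygen and the C10 methyl group trans and fixes C2, C5 and C10 relative to one another. Their absolute sense is decided by the C7 stereocentre, whose acrylate substituent takes the equatorial position of the chair-like forming ring B and so selects the furan face. Regiochemistry is fixed by the tether; the step needs this π-facial selectivity and survival of the adduct, which the single equatorial substituent and the cold quench of the Lewis acid should secure (reversion is possible only while the C3=C4 alkene exists, and that is consumed in step 9).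

**Step 8**
Reactants: 13 tert-butyl 2α,5α-epoxy-9-oxoeudesma-3,11(13)-dien-12-oate
Product: 15 tert-butyl 2α,5α-epoxy-9-[(trifluoromethanesulfonyl)oxy]eudesma-3,8,11(13)-trien-12-oate, via potassium enolate 14 (not isolated)
Conditions: KN(SiMe3)2, THF, −78 °C; then PhNTf2, −78 → −30 °C
Reagents that add atoms: N-phenylbis(trifluoromethanesulfonimide), O=S(=O)(N(c1ccccc1)S(=O)(=O)C(F)(F)F)C(F)(F)F
Why: Enolate O-triflation: the C9 ketone can enolise only toward C8 because C10 is quaternary, so a single C8=C9 enol triflate should form and no stereocentre is affected.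

**Step 9**
Reactants: 15 tert-butyl 2α,5α-epoxy-9-[(trifluoromethanesulfonyl)oxy]eudesma-3,8,11(13)-trien-12-oate
Product: 18 tert-butyl 2α,5α-epoxy-3-oxo-9-[(trifluoromethanesulfonyl)oxy]eudesma-4(15),8,11(13)-trien-12-oate, via allylic hydroperoxide 16 (not isolated), via peroxyacetate 17 (not isolated)
Conditions: O2, tetraphenylporphyrin (cat), visible light, CH2Cl2, 0 °C; then Ac2O, pyridine, DMAP (cat), 0 °C → rt
Reagents that add atoms: dioxygen, O=O
Why: Schenck ene reaction of singlet oxygen with the strained, electron-rich C3=C4 alkene can take hydrogen only from C15 (the other allylic hydrogen sits on the C2 bridgehead), which puts oxygen on C3 from the exo face and moves the alkene to C4(15), and Kornblum–DeLaMare-type dehydration of the acetylated hydroperoxide then gives the C3 ketone while the electron-poor acrylate and enol triflate stay inert.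

**Step 10**
Reactants: 18 tert-butyl 2α,5α-epoxy-3-oxo-9-[(trifluoromethanesulfonyl)oxy]eudesma-4(15),8,11(13)-trien-12-oate
Product: 19 tert-butyl 2α,5α-epoxy-3-oxoeudesma-4(15),8,11(13)-trien-12-oate
Conditions: Pd(OAc)2 (5 mol %), PPh3, HCO2H, Bu3N, DMF, 60 °C
Reagents that add atoms: none
Why: Palladium-catalysed formate reduction of the enol triflate (oxidative addition, formate exchange, decarboxylation, C–H reductive elimination) should give the C8=C9 alkene, and heating is safe because cycloreversion is no longer possible.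

**Step 11**
Reactants: 19 tert-butyl 2α,5α-epoxy-3-oxoeudesma-4(15),8,11(13)-trien-12-oate
Product: 20 2α,5α-epoxy-9α-iodo-3-oxoeudesma-4(15),11(13)-dien-12,8β-olide
Conditions: I2, NaHCO3, MeCN, 0 °C → rt, dark
Reagents that add atoms: iodine, II
Why: Iodolactonisation with participation of the tert-butyl ester: iodonium formation is reversible and only the ion on the α face of C8=C9 can be opened by the C12 carbonyl oxygen, which must attack C8 from the β face on which the C7 side chain sits (5-exo closure, trans-diaxial opening), so the cis-fused lactone with 8β-O and 9α-I should result while the tert-butyl group leaves as isobutene.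

**Step 12**
Reactants: 20 2α,5α-epoxy-9α-iodo-3-oxoeudesma-4(15),11(13)-dien-12,8β-olide
Product: 21 2α,5α-epoxy-3-oxoeudesma-4(15),11(13)-dien-12,8β-olide
Conditions: Bu3SnH (1.2 equiv), Et3B (cat), air, toluene, 0 °C → rt
Reagents that add atoms: none
Why: Radical chain dehalogenation replaces the secondary C9 iodide by hydrogen, iodine abstraction being much faster than addition of the tin radical to the enone or the α-methylene lactone, and the C9 stereocentre disappears.

**Step 13**
Reactants: 21 2α,5α-epoxy-3-oxoeudesma-4(15),11(13)-dien-12,8β-olide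
Product: 22 5α-hydroxy-3-oxoeudesma-4(15),11(13)-dien-12,8β-olide
Conditions: SmI2 (2.5 equiv), THF–MeOH, −78 °C
Reagents that add atoms: none
Why: Reductive cleavage of an α-alkoxy ketone: the C3 ketyl expels the C2–O bond, the samarium enolate is protonated at C2, and the bridge oxygen stays on C5 as the 5α-hydroxyl with the configuration set in step 7.

**Step 14**
Reactants: 22 5α-hydroxy-3-oxoeudesma-4(15),11(13)-dien-12,8β-olide
Product: 23 3β,5α-dihydroxyeudesma-4(15),11(13)-dien-12,8β-olide
Conditions: Me4NBH(OAc)3, MeCN–AcOH, −30 → −10 °C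
Reagents that add atoms: none
Why: Hydroxyl-directed Evans–Saksena reduction: the axial 5α-hydroxyl binds the borohydride and delivers hydride to the α face of the C3 ketone, which should give the equatorial 3β-alcohol (anti 1,3-diol) by 1,2-reduction without touching the lactone.

**Step 15**
Reactants: 23 3β,5α-dihydroxyeudesma-4(15),11(13)-dien-12,8β-olide
Product: 24 3β-angeloyloxy-5α-hydroxyeudesma-4(15),11(13)-dien-12,8β-olide
Conditions: angelic acid, 2,4,6-trichlorobenzoyl chloride, Et3N, toluene, rt; then 23, 80 °C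
Reagents that add atoms: angelic acid, C/C=C(/C)C(=O)O
Why: Yamaguchi-type esterification through the preformed mixed anhydride without nucleophilic catalyst acylates the secondary allylic 3β-hydroxyl, leaves the tertiary 5α-hydroxyl free and is the variant that keeps the Z geometry of the angelate.

**Step 16**
Reactants: 24 3β-angeloyloxy-5α-hydroxyeudesma-4(15),11(13)-dien-12,8β-olide
Product: 26 methyl 3β-angeloyloxy-5α,8β-dihydroxyeudesma-4(15),11(13)-dien-12-oate, via lithium carboxylate 25 (not isolated)
Conditions: LiOH·H2O (1.5 equiv), THF–H2O, 0 °C; evaporate; then MeI, DMF, rt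
Reagents that add atoms: lithium hydroxide, [Li+].[OH-]; iodomethane, CI
Why: Saponification of the strained cis-fused γ-lactone should be much faster than that of the hindered, conjugated angelate, and O-alkylation of the carboxylate salt with MeI gives the methyl ester without passing through the free hydroxy acid that would relactonise.

**Step 17**
Reactants: 26 methyl 3β-angeloyloxy-5α,8β-dihydroxyeudesma-4(15),11(13)-dien-12-oate
Product: 27 methyl 8β-acetoxy-3β-angeloyloxy-5α-hydroxyeudesma-4(15),11(13)-dien-12-oate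
Conditions: Ac2O, pyridine, DMAP (cat), CH2Cl2, 0 °C → rt
Reagents that add atoms: acetic anhydride, CC(=O)OC(C)=O
Why: DMAP-catalysed acetylation of the axial secondary 8β-hydroxyl, the only acylable hydroxyl left because the 5α-hydroxyl is tertiary, should give the target and block relactonisation.

**Compound list**

1 | N-methoxy-N-methylacetamide | CC(=O)N(C)OC | starting material
2 | tert-butyl 2-(bromomethyl)prop-2-enoate | C=C(CBr)C(=O)OC(C)(C)C | starting material
3 | lithium enolate of 1 | C=C(O[Li])N(C)OC | intermediate (not isolated)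
4 | tert-butyl 5-[methoxy(methyl)amino]-2-methylidene-5-oxopentanoate | C=C(CCC(=O)N(C)OC)C(=O)OC(C)(C)C | intermediate
5 | tert-butyl (2Z)-2-(bromomethyl)-5-[methoxy(methyl)amino]-5-oxopent-2-enoate | BrC/C(C(=O)OC(C)(C)C)=C\CC(=O)N(C)OC | intermediate
6 | 3-methylfuran-2-carbaldehyde | Cc1ccoc1C=O | starting material
7 | tert-butyl (3S,4R)-3-{2-[methoxy(methyl)amino]-2-oxoethyl}-2-methylidene-4-(3-methylfuran-2-yl)-4-[(trimethylsilyl)oxy]butanoate | C=C(C(=O)OC(C)(C)C)[C@H](CC(=O)N(C)OC)[C@@H](O[Si](C)(C)C)c1occc1C | intermediate (not isolated)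
8 | tert-butyl (3S,4R)-4-hydroxy-3-{2-[methoxy(methyl)amino]-2-oxoethyl}-2-methylidene-4-(3-methylfuran-2-yl)butanoate | C=C(C(=O)OC(C)(C)C)[C@H](CC(=O)N(C)OC)[C@@H](O)c1occc1C | intermediate
9 | tert-butyl (3S,4R)-4-[(1H-imidazol-1-ylcarbonothioyl)oxy]-3-{2-[methoxy(methyl)amino]-2-oxoethyl}-2-methylidene-4-(3-methylfuran-2-yl)butanoate | C=C(C(=O)OC(C)(C)C)[C@H](CC(=O)N(C)OC)[C@@H](OC(=S)n1ccnc1)c1occc1C | intermediate
10 | tert-butyl (3S)-5-[methoxy(methyl)amino]-2-methylidene-3-[(3-methylfuran-2-yl)methyl]-5-oxopentanoate | C=C(C(=O)OC(C)(C)C)[C@H](CC(=O)N(C)OC)Cc1occc1C | intermediate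
11 | bromomagnesium hemiaminal from 10 and isopropenylmagnesium bromide (carbinol carbon unassigned) | C=C(C(=O)OC(C)(C)C)[C@H](CC(O[Mg]Br)(N(C)OC)C(C)=C)Cc1occc1C | intermediate (not isolated)
12 | tert-butyl 2-[(2S)-5-methyl-1-(3-methylfuran-2-yl)-4-oxohex-5-en-2-yl]prop-2-enoate | C=C(C(=O)OC(C)(C)C)[C@H](CC(=O)C(C)=C)Cc1occc1C | intermediate
13 | tert-butyl 2α,5α-epoxy-9-oxoeudesma-3,11(13)-dien-12-oate (7αH, 10β-methyl) | C=C(C(=O)OC(C)(C)C)[C@H]1C[C@@]2(O3)C(C)=C[C@H]3C[C@]2(C)C(=O)C1 | intermediate
14 | potassium C8–C9 enolate of 13 | C=C(C(=O)OC(C)(C)C)[C@H]1C[C@@]2(O3)C(C)=C[C@H]3C[C@]2(C)C(O[K])=C1 | intermediate (not isolated)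
15 | tert-butyl 2α,5α-epoxy-9-[(trifluoromethanesulfonyl)oxy]eudesma-3,8,11(13)-trien-12-oate | C=C(C(=O)OC(C)(C)C)[C@H]1C[C@@]2(O3)C(C)=C[C@H]3C[C@]2(C)C(OS(=O)(=O)C(F)(F)F)=C1 | intermediate
16 | tert-butyl 2α,5α-epoxy-3α-hydroperoxy-9-[(trifluoromethanesulfonyl)oxy]eudesma-4(15),8,11(13)-trien-12-oate | C=C(C(=O)OC(C)(C)C)[C@H]1C[C@@]2(O3)C(=C)[C@H](OO)[C@H]3C[C@]2(C)C(OS(=O)(=O)C(F)(F)F)=C1 | intermediate (not isolated)
17 | tert-butyl 3α-(acetylperoxy)-2α,5α-epoxy-9-[(trifluoromethanesulfonyl)oxy]eudesma-4(15),8,11(13)-trien-12-oate | C=C(C(=O)OC(C)(C)C)[C@H]1C[C@@]2(O3)C(=C)[C@H](OOC(C)=O)[C@H]3C[C@]2(C)C(OS(=O)(=O)C(F)(F)F)=C1 | intermediate (not isolated)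
18 | tert-butyl 2α,5α-epoxy-3-oxo-9-[(trifluoromethanesulfonyl)oxy]eudesma-4(15),8,11(13)-trien-12-oate | C=C(C(=O)OC(C)(C)C)[C@H]1C[C@@]2(O3)C(=C)C(=O)[C@H]3C[C@]2(C)C(OS(=O)(=O)C(F)(F)F)=C1 | intermediate
19 | tert-butyl 2α,5α-epoxy-3-oxoeudesma-4(15),8,11(13)-trien-12-oate | C=C(C(=O)OC(C)(C)C)[C@H]1C[C@@]2(O3)C(=C)C(=O)[C@H]3C[C@]2(C)C=C1 | intermediate
20 | 2α,5α-epoxy-9α-iodo-3-oxoeudesma-4(15),11(13)-dien-12,8β-olide | C=C1C(=O)O[C@H]2[C@@H]1C[C@@]3(O4)C(=C)C(=O)[C@H]4C[C@]3(C)[C@@H]2I | intermediate
21 | 2α,5α-epoxy-3-oxoeudesma-4(15),11(13)-dien-12,8β-olide | C=C1C(=O)O[C@H]2[C@@H]1C[C@@]3(O4)C(=C)C(=O)[C@H]4C[C@]3(C)C2 | intermediate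
22 | 5α-hydroxy-3-oxoeudesma-4(15),11(13)-dien-12,8β-olide | C=C1C(=O)O[C@H]2[C@@H]1C[C@@]3(O)C(=C)C(=O)CC[C@]3(C)C2 | intermediate
23 | 3β,5α-dihydroxyeudesma-4(15),11(13)-dien-12,8β-olide | C=C1C(=O)O[C@H]2[C@@H]1C[C@@]3(O)C(=C)[C@@H](O)CC[C@]3(C)C2 | intermediate
24 | 3β-angeloyloxy-5α-hydroxyeudesma-4(15),11(13)-dien-12,8β-olide | C=C1C(=O)O[C@H]2[C@@H]1C[C@@]3(O)C(=C)[C@@H](OC(=O)/C(C)=C\C)CC[C@]3(C)C2 | intermediate
25 | lithium 3β-angeloyloxy-5α,8β-dihydroxyeudesma-4(15),11(13)-dien-12-oate | C=C(C(=O)[O-])[C@H]1C[C@@]2(O)C(=C)[C@@H](OC(=O)/C(C)=C\C)CC[C@]2(C)C[C@H]1O.[Li+] | intermediate (not isolated)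
26 | methyl 3β-angeloyloxy-5α,8β-dihydroxyeudesma-4(15),11(13)-dien-12-oate | C=C(C(=O)OC)[C@H]1C[C@@]2(O)C(=C)[C@@H](OC(=O)/C(C)=C\C)CC[C@]2(C)C[C@H]1O | intermediate
27 | methyl 8β-acetoxy-3β-angeloyloxy-5α-hydroxyeudesma-4(15),11(13)-dien-12-oate | C=C(C(=O)OC)[C@H]1C[C@@]2(O)C(=C)[C@@H](OC(=O)/C(C)=C\C)CC[C@]2(C)C[C@H]1OC(C)=O | target

**Step count**

Total step count: 17. Longest linear sequence: 17 steps (1 and 2 to 27; aldehyde 6 enters at step 3).

**Steps most likely to fail**

Step 7 (key cycloaddition). The adduct may revert to 12 when the Lewis acid complex warms, the aluminium reagent may cleave the tert-butyl ester, or the two furan faces may not be well differentiated. The fallback activates the dienophile as a cation instead of as a Lewis acid complex. It sets out from 12: 1,2-bis(trimethylsilyloxy)ethane and catalytic Me3SiOTf in CH2Cl2 at −78 °C should give the 2-isopropenyl-1,3-dioxolane F1. A further portion of Me3SiOTf at −78 to −40 °C opens the dioxolane to its 2-alkenyl-1,3-dioxolan-2-ylium ion, a much stronger dienophile, which should undergo the intramolecular ionic Diels–Alder reaction with the furan and reclose to the ketal of the adduct F2. Hydrolysis with pyridinium p-toluenesulfonate in aqueous acetone brings the route back to 13.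

Step 3 (asymmetric allylation). Facial control at the aldehyde or the syn/anti ratio may be insufficient, and either erodes the enantiomeric purity at C7. The fallback secures C7 by kinetic resolution. It sets out from 5 and 6: indium powder in THF–aqueous NH4Cl (Barbier allylation) should give the racemic syn alcohol, a mixture of 8 and its enantiomer F3. Sharpless kinetic resolution of 2-furylmethanols (Ti(OiPr)4, the diisopropyl tartrate antipode that consumes F3, tert-butyl hydroperoxide, molecular sieves, CH2Cl2, −20 °C) oxidises F3 by Achmatowicz-type ring expansion to the pyranone F4, which is separated. The alcohol left behind is 8, where the route is rejoined.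

Step 16 (lactone opening next to the angelate). Hydroxide may also cleave or isomerise the angelate, and the freed 8β-hydroxyl may close back onto the ester. The fallback puts the angelate on last, so that it never meets hydroxide. It sets out from 23: Et3SiCl and imidazole in DMF should silylate only the secondary hydroxyl and give the 3-O-triethylsilyl ether F5. LiOH in THF–H2O gives the lithium carboxylate F6, which MeI in DMF converts into the hydroxy methyl ester F7. Ac2O, pyridine and DMAP give the 8β-acetate F8, and HF·pyridine in THF removes the silyl group to give the 3β,5α-diol F9. Angeloylation of F9 under the conditions of step 15 returns the route at 27.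

**Further compounds**

F1 | step 7 | tert-butyl 2-[(2S)-1-(3-methylfuran-2-yl)-3-(2-isopropenyl-1,3-dioxolan-2-yl)propan-2-yl]prop-2-enoate | C=C(C(=O)OC(C)(C)C)[C@H](CC1(C(C)=C)OCCO1)Cc1occc1C
F2 | step 7 | tert-butyl 2α,5α-epoxy-9,9-(ethylenedioxy)eudesma-3,11(13)-dien-12-oate | C=C(C(=O)OC(C)(C)C)[C@H]1C[C@@]2(O3)C(C)=C[C@H]3C[C@]2(C)C4(OCCO4)C1
F3 | step 3 | tert-butyl (3R,4S)-4-hydroxy-3-{2-[methoxy(methyl)amino]-2-oxoethyl}-2-methylidene-4-(3-methylfuran-2-yl)butanoate | C=C(C(=O)OC(C)(C)C)[C@@H](CC(=O)N(C)OC)[C@H](O)c1occc1C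
F4 | step 3 | tert-butyl (3R)-3-[(2S)-6-hydroxy-4-methyl-3-oxo-3,6-dihydro-2H-pyran-2-yl]-5-[methoxy(methyl)amino]-2-methylidene-5-oxopentanoate (hemiacetal carbon unassigned) | C=C(C(=O)OC(C)(C)C)[C@@H](CC(=O)N(C)OC)[C@@H]1OC(O)C=C(C)C1=O
F5 | step 16 | 5α-hydroxy-3β-(triethylsilyloxy)eudesma-4(15),11(13)-dien-12,8β-olide | C=C1C(=O)O[C@H]2[C@@H]1C[C@@]3(O)C(=C)[C@@H](O[Si](CC)(CC)CC)CC[C@]3(C)C2
F6 | step 16 | lithium 5α,8β-dihydroxy-3β-(triethylsilyloxy)eudesma-4(15),11(13)-dien-12-oate | C=C(C(=O)[O-])[C@H]1C[C@@]2(O)C(=C)[C@@H](O[Si](CC)(CC)CC)CC[C@]2(C)C[C@H]1O.[Li+]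
F7 | step 16 | methyl 5α,8β-dihydroxy-3β-(triethylsilyloxy)eudesma-4(15),11(13)-dien-12-oate | C=C(C(=O)OC)[C@H]1C[C@@]2(O)C(=C)[C@@H](O[Si](CC)(CC)CC)CC[C@]2(C)C[C@H]1O
F8 | step 16 | methyl 8β-acetoxy-5α-hydroxy-3β-(triethylsilyloxy)eudesma-4(15),11(13)-dien-12-oate | C=C(C(=O)OC)[C@H]1C[C@@]2(O)C(=C)[C@@H](O[Si](CC)(CC)CC)CC[C@]2(C)C[C@H]1OC(C)=O
F9 | step 16 | methyl 8β-acetoxy-3β,5α-dihydroxyeudesma-4(15),11(13)-dien-12-oate | C=C(C(=O)OC)[C@H]1C[C@@]2(O)C(=C)[C@@H](O)CC[C@]2(C)C[C@H]1OC(C)=O
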